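## The problem

The target **17** is an achiral 18-membered macrocycle built from four rings. Ring A is a 2-methoxy-1,4-benzoquinone; its atoms are called Q1 (methoxy carbon), Q2 (CH), Q3 (C=O), Q4 (aryloxy carbon), Q5 (alkylated carbon) and Q6 (C=O). Q4 is bound through oxygen to meta-phenylene ring D, ring D is joined by a CH2CH2 bridge to ring C, ring C is joined by a diaryl ether oxygen to para-phenylene ring B, and a second CH2CH2 bridge runs from ring B back to Q5. There is no stereocentre and no stereogenic double bond, so nothing has to be set or relayed; the task is connectivity, ring closure and chemoselectivity. The quinone is a doubly vinylogous ester (OMe on Q1, OAr on Q4): hydroxide, alkoxides, amines and thiols displace its oxygen substituents, and hydrogenation or metal reductants take it to the hydroquinone, so basic hydrolysis, hydrogenolysis and organometallic steps must come before it is installed. The free phenol of ring C sits ortho to the diaryl ether oxygen on an electron-rich ring; it must be masked during any oxidative step and unmasked without base or strong nucleophile. The 18-membered ring has no templating element, so its closure must outrun oligomerisation. The enabling feature is that in the seco compound Q5 is an unsubstituted CH on the Q4=Q5 bond of a 2-methoxy-5-aryloxyquinone, an electron-poor alkene that traps nucleophilic alkyl radicals, while the ring B side chain can be carried one carbon longer as a 3-arylpropanoic acid whose oxidative decarboxylation gives exactly the ArCH2CH2 radical. Because the radical adduct is reoxidised to the quinone, the ring-closing bond and the final oxidation level are reached together; the only competing site is the CH at Q2.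

## Retrosynthesis

**17 from 16.** The last operation is removal of a protecting group from the ring C phenol. An acetate (**16**) is chosen because an acyl group makes ring C the least oxidisable aryl ether in the molecule during the ring closure. It can be removed by acid-catalysed methanolysis, under which the quinone is not exposed to base; methanol exchange at Q1 is degenerate and Q4 is shielded by the Q5 substituent.

**16 from 15 (key disconnection).** The Q5–CH2 bond is cut. The precursor is the open-chain quinone acid **15**; the forward reaction is a silver/persulfate decarboxylation whose primary radical adds to Q5 and whose adduct is oxidised back to the quinone. The neighbouring cuts are weaker: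
- Cutting Q4–O would require the C–C bond to be made intermolecularly first and two phenols to be told apart at the closure (kept as the fallback).
- Cutting a bibenzyl C–C bond (olefination and hydrogenation as the closure) would force ring A to be carried as a protected hydroquinone and oxidised late.
- Cutting the B–C diaryl ether would mean a hot, basic copper-mediated closure that a quinone does not survive.

The chosen cut removes one ring and one C–C bond and leaves a linear compound made from four simple aromatic pieces. The forward step must select Q5 over Q2, intramolecular over intermolecular addition, and carboxylate oxidation over arene oxidation.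

**15 from 13 and 12.** The acetate cannot be present while the quinone is attached under basic conditions, because a phenoxide would scramble it. Ring C is therefore carried as a methoxymethyl ether and the acid as a tert-butyl ester (**12**). Trifluoroacetic acid, harmless to the quinone, removes both at once to give phenol acid **13**, and acetylation gives **15**.

**12 from 9 and 11.** The Q4–O bond is cut to phenol **9** and 2-bromo-5-methoxy-1,4-benzoquinone **11**. Addition–elimination on the bromoquinone is preferred over oxidative addition of a phenol to methoxybenzoquinone: it is a standard route to aryloxyquinones, needs no oxidant, and the bromine-bearing carbon is β to the one carbonyl that the methoxy group does not deactivate. **11** comes from 1-bromo-2,4,5-trimethoxybenzene **10** by oxidative demethylation.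

**9 from 8, and 8 from 5 and 7.** The C–D bibenzyl bond is cut as an (E)-stilbene **8**, made by Horner–Wadsworth–Emmons reaction of aldehyde **5** with benzylphosphonate **7**. The phosphonate gives one alkene isomer and is made in one step from bromide **6**. One hydrogenation then saturates the alkene and frees the ring D phenol from its benzyl ether, leaving the methoxymethyl ether and tert-butyl ester untouched.

**5 from 4 and 2.** The B–C diaryl ether is cut between the ring B oxygen and the bromine-bearing carbon of ring C. Ullmann coupling of phenol **2** with aryl bromide **4** uses the halogen already present in 3-bromo-4-hydroxybenzaldehyde **3**. **4** is the methoxymethyl ether of **3**; **2** is the tert-butyl ester of 3-(4-hydroxyphenyl)propanoic acid **1**.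

## Roads not taken

**Alternative 1:** Ring B is built by a macrocyclising Diels–Alder reaction.
- Cut: two C–C bonds of ring B. The open-chain precursor **A1** carries a buta-1,3-dien-2-yl ether on the ring C oxygen and an ethynyl ketone on the ring A side chain; cycloaddition gives the macrocyclic cyclohexa-1,4-diene ketone **A2**.
- Merits: two skeletal bonds and the macrocycle form in one pericyclic step. The 2-oxygenated diene and the ynone are electronically matched for the required para pattern. The B–C ether needs no copper coupling, and no oxidant meets an electron-rich arene.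
- Weak points: the 2-aryloxydiene and the terminal ynone in **A1** are both prone to polymerisation and conjugate addition. A cycloaddition across a long tether has no entropic help and needs heat at high dilution. **A2** still needs aromatisation, removal of the benzylic ketone, loss of three benzyl groups and oxidation to the quinone. Ring A must first be made as a pentasubstituted arene.
- Comparison: this road forms more bonds in its key step and avoids radical and oxidant selectivity questions. The chosen plan sets against it a key step that ends one deprotection from **17**, and building blocks that are all simple aromatics.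

**Alternative 2:** The methoxyquinone is made last by squarate ring expansion.
- Cut: the Q6–Q1 bond. Thermolysis of the macrocyclic 4-hydroxy-4-(methoxyethynyl)cyclobutenone **A3** opens to an enynyl ketene that closes to the silyl-protected quinone **A4** (Moore rearrangement), followed by desilylation.
- Merits: the substitution pattern of ring A is fixed by construction, so there is no Q5/Q2 question. The quinone appears under neutral thermal conditions, and the ring expansion is an established reaction type. In regiochemical certainty this road is better than the chosen one.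
- Weak points: the macrocycle must already exist around an electrophilic cyclobutenedione, so the hard ring closure is only moved to another step on a more fragile substrate. The aryloxy group on the four-membered ring is a vinylogous aryl ester that an acetylide can displace. Methoxyethyne is not a shelf reagent. A heteroatom on the alkyne terminus can divert the diradical to a five-membered alkylidene cyclopentenedione.
- Comparison: the chosen plan accepts an uncertain site selectivity. It offsets this with the electronic bias of the weaker aryloxy donor, the geometry of the closure, and a much shorter route.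

**Alternative 3:** The B–C ether is closed by anodic phenol coupling.
- Cut: the O–C(ring C) bond. Anodic oxidation of the 2,6-dibromophenol **A5** lets the ring B phenol add ortho, and zinc reduction gives the macrocyclic ortho-hydroxy diaryl ether **A6**.
- Merits: this type of closure is established for macrocyclic diaryl ethers, it is phenol-selective, and it gives the ring C phenol free. In precedent for the ring-forming step it is better than the chosen plan.
- Weak points: two bromines must be introduced and one removed afterwards. Ring A has to be carried as a dibenzyl ether of a tetra-oxygenated arene, which is itself easily oxidised at the anode. Hydrogenolysis and a late hydroquinone-to-quinone oxidation next to a free phenol are still needed. The pentasubstituted ring A arene adds steps.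
- Comparison: the chosen plan is shorter (nine steps in the longest line) and reaches the quinone oxidation level without a late redox step. Its fallback is an ionic closure, which limits the exposure to the unprecedented step.

Key step: step 11

Remark: closure at Q2 instead of Q5 would give a 19-membered ring bridging Q4 and Q2 with the Q3 carbonyl inside the ring.
Assumption: 3-(4-hydroxyphenyl)propanoic acid, 3-bromo-4-hydroxybenzaldehyde, 1-(benzyloxy)-3-(bromomethyl)benzene and 1-bromo-2,4,5-trimethoxybenzene are taken as catalogue chemicals.

## Route

Step 1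
Reactants: 1 3-(4-hydroxyphenyl)propanoic acid
Product: 2 tert-butyl 3-(4-hydroxyphenyl)propanoate
Conditions: tert-butyl 2,2,2-trichloroacetimidate (2 equiv), CH2Cl2–cyclohexane, rt
Reagents that add atoms: tert-butyl 2,2,2-trichloroacetimidate, CC(C)(C)OC(=N)C(Cl)(Cl)Cl
Why: Imidate esterification; the carboxylic acid is acidic enough to protonate the imidate and capture the tert-butyl cation without added Lewis acid, whereas the phenol is not, so only the ester forms.

Step 2
Reactants: 3 3-bromo-4-hydroxybenzaldehyde
Product: 4 3-bromo-4-(methoxymethoxy)benzaldehyde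
Conditions: MOMCl, iPr2NEt, CH2Cl2, 0 °C → rt
Reagents that add atoms: chloromethyl methyl ether, COCCl
Why: Standard O-alkylation of a phenol to its methoxymethyl ether, a group that survives carbonate bases, phosphonate anions and hydrogenation and later falls to trifluoroacetic acid.

Step 3
Reactants: 4 3-bromo-4-(methoxymethoxy)benzaldehyde, 2 tert-butyl 3-(4-hydroxyphenyl)propanoate
Product: 5 tert-butyl 3-{4-[5-formyl-2-(methoxymethoxy)phenoxy]phenyl}propanoate
Conditions: CuI (10 mol%), N,N-dimethylglycine·HCl (30 mol%), Cs2CO3, 1,4-dioxane, 90 °C
Reagents that add atoms: none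
Why: Ligand-accelerated Ullmann diaryl ether coupling; amino acid ligands allow aryl bromides with ortho alkoxy groups to couple below 100 °C, and the non-enolisable aldehyde and the tert-butyl ester tolerate anhydrous carbonate.

Step 4
Reactants: 6 1-(benzyloxy)-3-(bromomethyl)benzene
Product: 7 diethyl {[3-(benzyloxy)phenyl]methyl}phosphonate
Conditions: P(OEt)3 (neat), 130 °C
Reagents that add atoms: triethyl phosphite, CCOP(OCC)OCC
Why: Michaelis–Arbuzov reaction of a benzylic bromide, driven by loss of bromoethane.

Step 5
Reactants: 5 tert-butyl 3-{4-[5-formyl-2-(methoxymethoxy)phenoxy]phenyl}propanoate, 7 diethyl {[3-(benzyloxy)phenyl]methyl}phosphonate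
Product: 8 tert-butyl 3-{4-[5-{(E)-2-[3-(benzyloxy)phenyl]ethenyl}-2-(methoxymethoxy)phenoxy]phenyl}propanoate
Conditions: KOtBu, THF, 0 °C → rt (phosphonate deprotonated first, then 5 added)
Reagents that add atoms: none
Why: Horner–Wadsworth–Emmons olefination; benzylphosphonate anions and aryl aldehydes give the (E)-stilbene through reversible addition and preferential collapse of the anti adduct, and tert-butoxide cannot transesterify the tert-butyl ester.

Step 6
Reactants: 8 tert-butyl 3-{4-[5-{(E)-2-[3-(benzyloxy)phenyl]ethenyl}-2-(methoxymethoxy)phenoxy]phenyl}propanoate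
Product: 9 tert-butyl 3-{4-[5-[2-(3-hydroxyphenyl)ethyl]-2-(methoxymethoxy)phenoxy]phenyl}propanoate
Conditions: H2 (1 atm), 10% Pd/C, EtOAc–EtOH, rt
Reagents that add atoms: none
Why: Catalytic hydrogenation saturates the stilbene and hydrogenolyses the benzyl ether in one operation; the acetal, tert-butyl ester and diaryl ether are inert, so only the ring D phenol is freed.

Step 7
Reactants: 10 1-bromo-2,4,5-trimethoxybenzene
Product: 11 2-bromo-5-methoxycyclohexa-2,5-diene-1,4-dione (2-bromo-5-methoxy-1,4-benzoquinone)
Conditions: (NH4)2Ce(NO3)6 (2.5 equiv), MeCN–H2O, 0 °C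
Reagents that add atoms: water, O
Why: Oxidative demethylation of a para-dimethoxyarene by tetravalent cerium; the 2- and 5-methoxy groups are para to each other, water adds at both ipso carbons of the oxidised ring and methanol leaves, so the bromine and the 4-methoxy group end up para across the quinone.

Step 8
Reactants: 9 tert-butyl 3-{4-[5-[2-(3-hydroxyphenyl)ethyl]-2-(methoxymethoxy)phenoxy]phenyl}propanoate, 11 2-bromo-5-methoxycyclohexa-2,5-diene-1,4-dione
Product: 12 tert-butyl 3-{4-[5-(2-{3-[(4-methoxy-3,6-dioxocyclohexa-1,4-dien-1-yl)oxy]phenyl}ethyl)-2-(methoxymethoxy)phenoxy]phenyl}propanoate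
Conditions: K2CO3, MeCN, 0 °C → rt (11, 1.2 equiv)
Reagents that add atoms: none
Why: Nucleophilic vinylic substitution (addition–elimination) of a haloquinone by a phenoxide; the bromine-bearing carbon is β to the carbonyl that is not deactivated by the methoxy group and bromide is the better leaving group, so the 2-aryloxy-5-methoxyquinone results, and it is a less reactive electrophile than 11.

Step 9
Reactants: 12 tert-butyl 3-{4-[5-(2-{3-[(4-methoxy-3,6-dioxocyclohexa-1,4-dien-1-yl)oxy]phenyl}ethyl)-2-(methoxymethoxy)phenoxy]phenyl}propanoate
Product: 13 3-{4-[2-hydroxy-5-(2-{3-[(4-methoxy-3,6-dioxocyclohexa-1,4-dien-1-yl)oxy]phenyl}ethyl)phenoxy]phenyl}propanoic acid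
Conditions: TFA–CH2Cl2 (1:4), H2O (5 equiv), 0 °C → rt
Reagents that add atoms: none
Why: Acidolysis removes the tert-butyl ester (as isobutene) and the methoxymethyl acetal together; the acid is non-nucleophilic, so the aryloxy-methoxyquinone is not attacked, and water traps the cations released.

Step 10
Reactants: 13 3-{4-[2-hydroxy-5-(2-{3-[(4-methoxy-3,6-dioxocyclohexa-1,4-dien-1-yl)oxy]phenyl}ethyl)phenoxy]phenyl}propanoic acid
Product: 15 3-{4-[2-(acetyloxy)-5-(2-{3-[(4-methoxy-3,6-dioxocyclohexa-1,4-dien-1-yl)oxy]phenyl}ethyl)phenoxy]phenyl}propanoic acid, via mixed carboxylic acetic anhydride 14 (not isolated)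
Conditions: Ac2O (3 equiv), pyridine, CH2Cl2, 0 °C → rt; then H2O, rt
Reagents that add atoms: acetic anhydride, CC(=O)OC(C)=O
Why: Pyridine-mediated O-acetylation of a phenol; the carboxyl group is converted in part to the mixed anhydride 14, which the aqueous pyridine quench cleaves at the acetyl carbonyl, and without strong acid the quinone does not undergo Thiele–Winter acetoxylation.

Step 11
Reactants: 15 3-{4-[2-(acetyloxy)-5-(2-{3-[(4-methoxy-3,6-dioxocyclohexa-1,4-dien-1-yl)oxy]phenyl}ethyl)phenoxy]phenyl}propanoic acid
Product: 16 macrocyclic quinone acetate (the O-acetyl derivative of 17 at the ring C phenol; Q5 bonded to the CH2CH2 bridge of ring B, 18-membered ring)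
Conditions: AgNO3 (0.3 equiv), (NH4)2S2O8 (2.5 equiv), degassed MeCN–H2O (1:1), 65 °C, argon; 15 and the persulfate added separately by syringe pump over 10 h, final concentration about 1 mM
Reagents that add atoms: none
Why: Proposed new method: persulfate oxidises monovalent silver to divalent silver, which oxidises the bound carboxylate of 15; loss of CO2 gives the primary 2-arylethyl radical, which adds to Q5 of the tethered quinone, and the semiquinone-type adduct loses a proton and is oxidised back to the quinone, forming the Q5–CH2 bond and the macrocycle in one operation. The closest known reaction type is the intermolecular AgNO3/persulfate decarboxylative alkylation of quinones (Jacobsen–Torssell, Minisci-type), which accepts 3-arylpropanoic acids and alkoxy- or hydroxy-substituted quinones; its use as a macrocyclisation is new. The closure is an 18-endo-trig radical addition (Q4 and Q5 both lie in the new ring), and no stereocentre is created. Selectivity for Q5 over Q2 should follow from the weaker donor on Q4 (an aryloxy oxygen shared with ring D) compared with the methoxy group on Q1, which leaves the Q4=Q5 bond the more electron-poor, and from the shorter reach to the carbon next to the tether oxygen, without an inward-pointing carbonyl. Slow addition of 15 and oxidant should keep the stationary concentration of unreacted quinone below the effective molarity of the closure, so intramolecular addition wins over oligomerisation. The product resists a second alkylation because its only remaining CH (Q2) lies on the methoxy-deactivated double bond. Chemoselectivity of the oxidant rests on inner-sphere oxidation of the carboxylate, on ring C being deactivated as its acetate and ring D as a quinonyl ether, and on the 1,2-aryl shift of the 2-arylethyl radical being degenerate.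

Step 12
Reactants: 16 macrocyclic quinone acetate
Product: 17 the target quinone (CNP0332646.0)
Conditions: TsOH·H2O (0.3 equiv), MeOH–CH2Cl2 (3:1), rt → 35 °C
Reagents that add atoms: none
Why: Acid-catalysed transesterification of an aryl acetate with methanol; the sulfonic acid is non-nucleophilic, exchange of methanol at Q1 is degenerate, and Q4 is shielded by the Q5 substituent and the ring, so the aryloxyquinone should persist.

## Compound list

1 | 3-(4-hydroxyphenyl)propanoic acid | OC(=O)CCc1ccc(O)cc1 | starting material
2 | tert-butyl 3-(4-hydroxyphenyl)propanoate | CC(C)(C)OC(=O)CCc1ccc(O)cc1 | intermediate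
3 | 3-bromo-4-hydroxybenzaldehyde | O=Cc1ccc(O)c(Br)c1 | starting material
4 | 3-bromo-4-(methoxymethoxy)benzaldehyde | COCOc1ccc(C=O)cc1Br | intermediate
5 | tert-butyl 3-{4-[5-formyl-2-(methoxymethoxy)phenoxy]phenyl}propanoate | COCOc1ccc(C=O)cc1Oc1ccc(CCC(=O)OC(C)(C)C)cc1 | intermediate
6 | 1-(benzyloxy)-3-(bromomethyl)benzene | BrCc1cccc(OCc2ccccc2)c1 | starting material
7 | diethyl {[3-(benzyloxy)phenyl]methyl}phosphonate | CCOP(=O)(Cc1cccc(OCc2ccccc2)c1)OCC | intermediate
8 | tert-butyl 3-{4-[5-{(E)-2-[3-(benzyloxy)phenyl]ethenyl}-2-(methoxymethoxy)phenoxy]phenyl}propanoate | COCOc1ccc(/C=C/c2cccc(OCc3ccccc3)c2)cc1Oc1ccc(CCC(=O)OC(C)(C)C)cc1 | intermediate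
9 | tert-butyl 3-{4-[5-[2-(3-hydroxyphenyl)ethyl]-2-(methoxymethoxy)phenoxy]phenyl}propanoate | COCOc1ccc(CCc2cccc(O)c2)cc1Oc1ccc(CCC(=O)OC(C)(C)C)cc1 | intermediate
10 | 1-bromo-2,4,5-trimethoxybenzene | COc1cc(OC)c(Br)cc1OC | starting material
11 | 2-bromo-5-methoxycyclohexa-2,5-diene-1,4-dione | COC1=CC(=O)C(Br)=CC1=O | intermediate
12 | tert-butyl 3-{4-[5-(2-{3-[(4-methoxy-3,6-dioxocyclohexa-1,4-dien-1-yl)oxy]phenyl}ethyl)-2-(methoxymethoxy)phenoxy]phenyl}propanoate | COC1=CC(=O)C(Oc2cccc(CCc3ccc(OCOC)c(Oc4ccc(CCC(=O)OC(C)(C)C)cc4)c3)c2)=CC1=O | intermediate
13 | 3-{4-[2-hydroxy-5-(2-{3-[(4-methoxy-3,6-dioxocyclohexa-1,4-dien-1-yl)oxy]phenyl}ethyl)phenoxy]phenyl}propanoic acid | COC1=CC(=O)C(Oc2cccc(CCc3ccc(O)c(Oc4ccc(CCC(=O)O)cc4)c3)c2)=CC1=O | intermediate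
14 | acetic 3-{4-[2-(acetyloxy)-5-(2-{3-[(4-methoxy-3,6-dioxocyclohexa-1,4-dien-1-yl)oxy]phenyl}ethyl)phenoxy]phenyl}propanoic anhydride | COC1=CC(=O)C(Oc2cccc(CCc3ccc(OC(C)=O)c(Oc4ccc(CCC(=O)OC(C)=O)cc4)c3)c2)=CC1=O | intermediate (not isolated)
15 | 3-{4-[2-(acetyloxy)-5-(2-{3-[(4-methoxy-3,6-dioxocyclohexa-1,4-dien-1-yl)oxy]phenyl}ethyl)phenoxy]phenyl}propanoic acid | COC1=CC(=O)C(Oc2cccc(CCc3ccc(OC(C)=O)c(Oc4ccc(CCC(=O)O)cc4)c3)c2)=CC1=O | intermediate
16 | macrocyclic quinone acetate: 18-membered ring Q4–O–ring D (1,3)–CH2CH2–ring C–O–ring B (1,4)–CH2CH2–Q5, ring C carrying OAc para to its CH2CH2 and ortho to the ether oxygen, OMe on Q1 | COC1=CC(=O)C2=C(CCc3ccc(cc3)Oc3cc(ccc3OC(C)=O)CCc3cccc(c3)O2)C1=O | intermediate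
17 | target quinone CNP0332646.0: as 16 with a free ring C phenol | COC1=CC(=O)C2=C(CCc3ccc(cc3)Oc3cc(ccc3O)CCc3cccc(c3)O2)C1=O | target

## Step count and risks

Total: 12 steps. Longest linear sequence: 9 steps (step 1 or 2, then steps 3, 5, 6, 8, 9, 10, 11, 12).

**Step 11 (key step, proposed new method).**
- What may go wrong: intermolecular radical addition and oligomerisation outrunning the ring closure; attack at Q2; oxidation of the aryl ether rings by divalent silver or sulfate radical anion in place of decarboxylation.
- Fallback (known reaction types; the C–C bond is made intermolecularly and the ring is closed at Q4–O), setting out from 9 and returning at 17: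
  - TFA in CH2Cl2 removes acetal and ester from 9 to give 3-{4-[2-hydroxy-5-[2-(3-hydroxyphenyl)ethyl]phenoxy]phenyl}propanoic acid F1.
  - Ac2O in aqueous NaOH at 0 °C acetylates both phenols to give 3-{4-[2-(acetyloxy)-5-{2-[3-(acetyloxy)phenyl]ethyl}phenoxy]phenyl}propanoic acid F2.
  - Intermolecular AgNO3/(NH4)2S2O8 decarboxylative alkylation of an excess of bromoquinone 11 with F2 should occur at the CH next to the bromine-bearing carbon, giving 2-bromo-3-(2-{4-[2-(acetyloxy)-5-{2-[3-(acetyloxy)phenyl]ethyl}phenoxy]phenyl}ethyl)-5-methoxy-1,4-benzoquinone F3.
  - TsOH in methanol removes both acetates to give 2-bromo-3-(2-{4-[2-hydroxy-5-[2-(3-hydroxyphenyl)ethyl]phenoxy]phenyl}ethyl)-5-methoxy-1,4-benzoquinone F4.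
  - Cs2CO3 in MeCN at high dilution closes the ring by phenoxide addition–elimination at the bromine-bearing Q4, giving 17 directly. Only the ring D phenoxide can reach Q4 within the molecule; the ring C phenoxide would have to close a 12-membered ring across para-phenylene B.

**Step 12.**
- What may go wrong: acid-catalysed exchange of the ring D aryloxy group on Q4 by methanol, opening the macrocycle, competing with acetate methanolysis.
- Fallback, from 16 to 17: aqueous Na2S2O4 reduces 16 to the hydroquinone of the macrocyclic acetate F5, which is no longer an electrophile. K2CO3 in degassed MeOH under argon cleaves the acetate to the hydroquinone of the target F6. Air or Ag2O then reoxidises ring A to give 17.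

**Step 8.**
- What may go wrong: phenoxide attack at the wrong quinone position (displacement of methoxide, or addition at a CH followed by loss of HBr), a second substitution, or base-induced decomposition of the quinone.
- Fallback, from 9 to 12, which builds ring A as an arene and oxidises it while ring C is still protected:
  - Chan–Lam–Evans coupling of 9 with [3-(benzyloxy)-4-methoxyphenyl]boronic acid (Cu(OAc)2, pyridine, 4 Å sieves, air) gives tert-butyl 3-{4-[5-(2-{3-[3-(benzyloxy)-4-methoxyphenoxy]phenyl}ethyl)-2-(methoxymethoxy)phenoxy]phenyl}propanoate F7.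
  - H2 over 10% Pd/C gives tert-butyl 3-{4-[5-(2-{3-[3-hydroxy-4-methoxyphenoxy]phenyl}ethyl)-2-(methoxymethoxy)phenoxy]phenyl}propanoate F8.
  - Teuber oxidation with (KSO3)2NO in buffered aqueous acetone oxidises the phenol at its free para position to the para-quinone 12.

**Step 3.**
- What may go wrong: slow oxidative addition at the hindered, electron-rich ortho-alkoxy aryl bromide, leading to reductive loss of bromine or degradation of the aldehyde on prolonged heating with carbonate.
- Fallback, from 4 to 5:
  - Miyaura borylation (B2pin2, Pd(dppf)Cl2, KOAc, dioxane, 80 °C) gives 4-(methoxymethoxy)-3-(4,4,5,5-tetramethyl-1,3,2-dioxaborolan-2-yl)benzaldehyde F9.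
  - NaIO4/NH4OAc in aqueous acetone gives [5-formyl-2-(methoxymethoxy)phenyl]boronic acid F10.
  - Chan–Lam–Evans coupling with phenol 2 (Cu(OAc)2, pyridine, 4 Å sieves, air, rt) gives 5 at room temperature.

## Further compounds

F1 | step 11 | 3-{4-[2-hydroxy-5-[2-(3-hydroxyphenyl)ethyl]phenoxy]phenyl}propanoic acid | OC(=O)CCc1ccc(Oc2cc(CCc3cccc(O)c3)ccc2O)cc1
F2 | step 11 | 3-{4-[2-(acetyloxy)-5-{2-[3-(acetyloxy)phenyl]ethyl}phenoxy]phenyl}propanoic acid | OC(=O)CCc1ccc(Oc2cc(CCc3cccc(OC(C)=O)c3)ccc2OC(C)=O)cc1
F3 | step 11 | 2-bromo-3-(2-{4-[2-(acetyloxy)-5-{2-[3-(acetyloxy)phenyl]ethyl}phenoxy]phenyl}ethyl)-5-methoxy-1,4-benzoquinone | COC1=CC(=O)C(Br)=C(CCc2ccc(Oc3cc(CCc4cccc(OC(C)=O)c4)ccc3OC(C)=O)cc2)C1=O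
F4 | step 11 | 2-bromo-3-(2-{4-[2-hydroxy-5-[2-(3-hydroxyphenyl)ethyl]phenoxy]phenyl}ethyl)-5-methoxy-1,4-benzoquinone | COC1=CC(=O)C(Br)=C(CCc2ccc(Oc3cc(CCc4cccc(O)c4)ccc3O)cc2)C1=O
F5 | step 12 | hydroquinone of the macrocyclic acetate 16 (ring A as the 1,4-diol) | COc1cc(O)c2c(CCc3ccc(cc3)Oc3cc(ccc3OC(C)=O)CCc3cccc(c3)O2)c1O
F6 | step 12 | hydroquinone of the target 17 (ring A as the 1,4-diol, ring C phenol free) | COc1cc(O)c2c(CCc3ccc(cc3)Oc3cc(ccc3O)CCc3cccc(c3)O2)c1O
F7 | step 8 | tert-butyl 3-{4-[5-(2-{3-[3-(benzyloxy)-4-methoxyphenoxy]phenyl}ethyl)-2-(methoxymethoxy)phenoxy]phenyl}propanoate | COc1ccc(Oc2cccc(CCc3ccc(OCOC)c(Oc4ccc(CCC(=O)OC(C)(C)C)cc4)c3)c2)cc1OCc1ccccc1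
F8 | step 8 | tert-butyl 3-{4-[5-(2-{3-[3-hydroxy-4-methoxyphenoxy]phenyl}ethyl)-2-(methoxymethoxy)phenoxy]phenyl}propanoate | COc1ccc(Oc2cccc(CCc3ccc(OCOC)c(Oc4ccc(CCC(=O)OC(C)(C)C)cc4)c3)c2)cc1O
F9 | step 3 | 4-(methoxymethoxy)-3-(4,4,5,5-tetramethyl-1,3,2-dioxaborolan-2-yl)benzaldehyde | COCOc1ccc(C=O)cc1B1OC(C)(C)C(C)(C)O1
F10 | step 3 | [5-formyl-2-(methoxymethoxy)phenyl]boronic acid | COCOc1ccc(C=O)cc1B(O)O
A1 | alternative 1 | 1-[3,6-bis(benzyloxy)-2-(3-{2-[4-(benzyloxy)-3-(buta-1,3-dien-2-yloxy)phenyl]ethyl}phenoxy)-5-methoxyphenyl]but-3-yn-2-one | COc1cc(OCc2ccccc2)c(Oc2cccc(CCc3ccc(OCc4ccccc4)c(OC(=C)C=C)c3)c2)c(CC(=O)C#C)c1OCc1ccccc1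
A2 | alternative 1 | macrocyclic cyclohexa-1,4-diene ketone (ring B at the dihydro level, C=O next to the ring A CH2, rings A and C as benzyl ethers) | COc1cc(OCc2ccccc2)c2c(CC(=O)C3=CCC(=CC3)Oc3cc(ccc3OCc3ccccc3)CCc3cccc(c3)O2)c1OCc1ccccc1
A3 | alternative 2 | macrocyclic 4-hydroxy-4-(methoxyethynyl)cyclobut-2-en-1-one (ring D oxygen on C3, ethano bridge to ring B on C2, ring C phenol as tert-butyldimethylsilyl ether) | COC#CC1(O)C(=O)C2=C1Oc1cccc(CCc3ccc(O[Si](C)(C)C(C)(C)C)c(Oc4ccc(CC2)cc4)c3)c1
A4 | alternative 2 | ring C tert-butyldimethylsilyl ether of the target quinone | COC1=CC(=O)C2=C(CCc3ccc(cc3)Oc3cc(ccc3O[Si](C)(C)C(C)(C)C)CCc3cccc(c3)O2)C1=O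
A5 | alternative 3 | open-chain 2,6-dibromophenol (ring C) with free ring B phenol, ring A as dibenzyl ether of the hydroquinone | COc1cc(OCc2ccccc2)c(Oc2cccc(CCc3cc(Br)c(O)c(Br)c3)c2)c(CCc2ccc(O)cc2)c1OCc1ccccc1
A6 | alternative 3 | macrocycle with free ring C phenol, one ortho bromine, ring A as dibenzyl ether of the hydroquinone | COc1cc(OCc2ccccc2)c2c(CCc3ccc(cc3)Oc3cc(cc(Br)c3O)CCc3cccc(c3)O2)c1OCc1ccccc1
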